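**Retrosynthetic overview**

1. The hydrogen sulfate comes from the primary alcohol, and the alcohol from an N-benzyl-N-phenyl amide by hydride reduction (the amide carbon becomes the CH2O carbon).
2. Key C–C bond: amide α-carbon to the first CH2 of the olefinic arm. A racemic α-bromo amide carrying the furylpropyl arm reacts as an α-carbonyl electrophile (enolonium-type a2 synthon) with a homoallylic alkylzinc carrying the carbocycle, under nickel/Pybox stereoconvergent coupling that sets the (S) centre.
3. The alkylzinc comes from an E-homoallylic alcohol, made from a terminal alkyne by zirconium-catalysed methylalumination and oxirane opening (E-trisubstituted olefin).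
4. The alkyne comes from asymmetric conjugate methylation of a 2-methylcyclohexenone with anti-butynylation of the enolate (both ring stereocentres), enol triflate methylation and an alkyne zipper.
5. No ring is formed: the carbocycle is bought as the enone and the furan as a bromofuran, which is joined to a pentenamide by B-alkyl Suzuki coupling before α-bromination.

Assumption: the target is the free hydrogen sulfate as drawn; it is liberated from its pyridinium salt only in the last operation (the sodium salt would be the storage form).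

**Route**

Step 1
Reactants: 1 2-methylcyclohex-2-en-1-one; 2 1-bromobut-2-yne
Product: 5 (2S,3R)-2-(but-2-yn-1-yl)-2,3-dimethylcyclohexan-1-one, via dimethylaluminium enolate 3 (not isolated), via lithium aluminate enolate 4 (not isolated)
Conditions: Me3Al (1.4 equiv), Cu(O2CC4H3S) (copper thiophene-2-carboxylate, monovalent copper, 2 mol %), binaphthol/bis(1-phenylethyl)amine phosphoramidite ligand (4 mol %, the enantiomer that gives the 3R adduct), Et2O, -30 °C; then MeLi (1.4 equiv), THF/DMPU, -30 °C; then 2, -30 → 0 °C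
Reagents that add atoms: trimethylaluminium, C[Al](C)C
Why: Copper-catalysed asymmetric conjugate addition sets the 3R methyl centre under ligand control, and the tetrasubstituted enolate, activated as its lithium ate complex, is C-alkylated by the reactive propargylic bromide on the face anti to the neighbouring methyl, which gives the cis-dimethyl 2S,3R ketone (expected about 8:1, minor isomer removed by chromatography).

Step 2
Reactants: 5 (2S,3R)-2-(but-2-yn-1-yl)-2,3-dimethylcyclohexan-1-one
Product: 7 (5R,6S)-6-(but-2-yn-1-yl)-5,6-dimethylcyclohex-1-en-1-yl trifluoromethanesulfonate, via lithium enolate 6 (not isolated)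
Conditions: LiN(iPr)2, THF, -78 °C; then PhNTf2, -78 → 0 °C
Reagents that add atoms: N-phenylbis(trifluoromethanesulfonimide), O=S(=O)(N(c1ccccc1)S(=O)(=O)C(F)(F)F)C(F)(F)F
Why: Enolate O-triflation gives a single regioisomer because the ketone has only one enolisable α-position (the other α-carbon is quaternary), so the future ring double bond is fixed in place.

Step 3
Reactants: 7 (5R,6S)-6-(but-2-yn-1-yl)-5,6-dimethylcyclohex-1-en-1-yl trifluoromethanesulfonate
Product: 8 (5R,6S)-6-(but-2-yn-1-yl)-1,5,6-trimethylcyclohex-1-ene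
Conditions: MeMgBr, Fe(acac)3 (5 mol %), THF/NMP, -30 °C
Reagents that add atoms: methylmagnesium bromide, C[Mg]Br
Why: Iron-catalysed Kumada-type cross-coupling of the enol triflate (Fürstner conditions) installs the vinylic methyl at low temperature without touching the unactivated internal alkyne or the stereocentres.

Step 4
Reactants: 8 (5R,6S)-6-(but-2-yn-1-yl)-1,5,6-trimethylcyclohex-1-ene
Product: 10 (5R,6S)-6-(but-3-yn-1-yl)-1,5,6-trimethylcyclohex-1-ene, via potassium acetylide 9 (not isolated)
Conditions: KNH(CH2)3NH2 (from KH and H2N(CH2)3NH2), H2N(CH2)3NH2, 0 °C → rt; then H2O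
Reagents that add atoms: none
Why: Alkyne zipper reaction, in which the amide base moves the triple bond through the allene to the free chain end and irreversible formation of the terminal acetylide drives the equilibrium, while the ring olefin already sits in its most substituted position and neither stereocentre carries an acidic hydrogen.

Step 5
Reactants: 10 (5R,6S)-6-(but-3-yn-1-yl)-1,5,6-trimethylcyclohex-1-ene; 11 oxirane
Product: 14 (3E)-4-methyl-6-[(1S,6R)-1,2,6-trimethylcyclohex-2-en-1-yl]hex-3-en-1-ol, via alkenyldimethylalane 12 (not isolated), via lithium alkenylalanate 13 (not isolated)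
Conditions: Me3Al (2.5 equiv), Cp2ZrCl2 (0.25 equiv), CH2Cl2, 0 °C → rt; volatiles removed; n-BuLi, hexane/THF, 0 °C; then 11, 0 °C → rt
Reagents that add atoms: trimethylaluminium, C[Al](C)C
Why: Negishi zirconium-catalysed carboalumination adds methyl and aluminium syn with the metal on the terminal carbon (E geometry, typically above 98:2), and the derived lithium alkenylalanate opens oxirane with retention of olefin geometry to give the homoallylic alcohol.

Step 6
Reactants: 14 (3E)-4-methyl-6-[(1S,6R)-1,2,6-trimethylcyclohex-2-en-1-yl]hex-3-en-1-ol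
Product: 15 (5R,6S)-6-[(3E)-6-iodo-3-methylhex-3-en-1-yl]-1,5,6-trimethylcyclohex-1-ene
Conditions: I2, PPh3, imidazole, CH2Cl2, 0 °C
Reagents that add atoms: iodine, II
Why: Appel-type iodination (Garegg–Samuelsson conditions) converts the unhindered primary alcohol into the iodide by SN2 displacement of the oxyphosphonium group, leaving both olefins and the stereocentres untouched.

Step 7
Reactants: 16 pent-4-enoyl chloride; 17 N-benzylaniline
Product: 18 N-benzyl-N-phenylpent-4-enamide
Conditions: Et3N, DMAP (cat.), CH2Cl2, 0 °C → rt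
Reagents that add atoms: none
Why: Simple N-acylation of the secondary aniline gives the N-benzyl-N-phenyl amide group that the later nickel coupling needs.

Step 8
Reactants: 18 N-benzyl-N-phenylpent-4-enamide; 19 3-bromofuran
Product: 21 N-benzyl-5-(furan-3-yl)-N-phenylpentanamide, via B-alkyl-9-BBN borane 20 (not isolated)
Conditions: 9-BBN, THF, rt; then 19, PdCl2(dppf) (3 mol %), K3PO4 (aq), DMF, 60 °C
Reagents that add atoms: none
Why: Anti-Markovnikov hydroboration of the terminal alkene followed by B-alkyl Suzuki–Miyaura coupling attaches the chain to position 3 of the furan, and the tertiary amide is inert to both operations.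

Step 9
Reactants: 21 N-benzyl-5-(furan-3-yl)-N-phenylpentanamide
Product: 23 rac-N-benzyl-2-bromo-5-(furan-3-yl)-N-phenylpentanamide, via lithium amide enolate 22 (not isolated)
Conditions: LiN(iPr)2, THF, -78 °C; enolate added to BrCCl2CCl2Br, THF, -78 °C
Reagents that add atoms: 1,2-dibromo-1,1,2,2-tetrachloroethane, BrC(Cl)(Cl)C(Cl)(Cl)Br
Why: Electrophilic α-bromination of the amide enolate by a mild positive-bromine donor (which collapses to tetrachloroethene) is fast at -78 °C where the furan is not attacked, and the racemic product is exactly what the stereoconvergent coupling uses.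

Step 10
Reactants: 15 (5R,6S)-6-[(3E)-6-iodo-3-methylhex-3-en-1-yl]-1,5,6-trimethylcyclohex-1-ene; 23 rac-N-benzyl-2-bromo-5-(furan-3-yl)-N-phenylpentanamide
Product: 25 (2S,5E)-N-benzyl-2-[3-(furan-3-yl)propyl]-6-methyl-N-phenyl-8-[(1S,6R)-1,2,6-trimethylcyclohex-2-en-1-yl]oct-5-enamide, via alkylzinc iodide 24 (not isolated)
Conditions: 15, Zn dust (I2-activated), 1,3-dimethyl-2-imidazolidinone (DMI), 40 °C; then 23 (1.0 equiv, 24 1.3 equiv), NiCl2·DME (10 mol %), (R)-(i-Pr)-Pybox (13 mol %), DMI/THF, 0 °C, 24 h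
Reagents that add atoms: none
Why: Stereoconvergent nickel-catalysed Negishi coupling of a racemic secondary α-bromo amide (Fu conditions), in which both enantiomers of 23 funnel through one α-amido radical/nickel enolate so that the amide α-carbon acts as the electrophile toward the alkylzinc carbon, and the (R)-Pybox ligand sets the new centre as S (expected 90% ee or better, the sense known for simple 2-bromobutanamides where the zinc-derived chain outranks the bromide-derived chain; the antipodal ligand is the remedy if the sense proves opposite).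

Step 11
Reactants: 25 (2S,5E)-N-benzyl-2-[3-(furan-3-yl)propyl]-6-methyl-N-phenyl-8-[(1S,6R)-1,2,6-trimethylcyclohex-2-en-1-yl]oct-5-enamide
Product: 26 (2S,5E)-2-[3-(furan-3-yl)propyl]-6-methyl-8-[(1S,6R)-1,2,6-trimethylcyclohex-2-en-1-yl]oct-5-en-1-ol
Conditions: LiAlH4, THF, 0 °C → rt
Reagents that add atoms: none
Why: Hydride reduction of the anilide proceeds by C–N cleavage of the tetrahedral intermediate (the N-benzylanilide is a good leaving group) to the aldehyde and on to the primary alcohol, without epimerising the α-centre and without touching furan or olefins.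

Step 12
Reactants: 26 (2S,5E)-2-[3-(furan-3-yl)propyl]-6-methyl-8-[(1S,6R)-1,2,6-trimethylcyclohex-2-en-1-yl]oct-5-en-1-ol
Product: 28 (2S,5E)-2-[3-(furan-3-yl)propyl]-6-methyl-8-[(1S,6R)-1,2,6-trimethylcyclohex-2-en-1-yl]oct-5-en-1-yl hydrogen sulfate (target), via pyridinium sulfate salt 27 (not isolated)
Conditions: SO3·pyridine (3 equiv), pyridine, 0 °C → rt; then sulfonic acid resin (H+ form), MeOH, 0 °C
Reagents that add atoms: sulfur trioxide pyridine complex, [O-]S(=O)(=O)[n+]1ccccc1
Why: O-Sulfation of the unhindered primary alcohol with the mild SO3·pyridine complex followed by cold proton exchange gives the hydrogen sulfate while the furan and the trisubstituted olefins stay intact.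

**Compound list**

1 | 2-methylcyclohex-2-en-1-one | CC1=CCCCC1=O | starting material
2 | 1-bromobut-2-yne | CC#CCBr | starting material
3 | dimethylaluminium (3R)-2,3-dimethylcyclohex-1-en-1-olate | C[Al](C)OC1=C(C)[C@H](C)CCC1 | intermediate (not isolated)
4 | lithium trimethyl[(3R)-2,3-dimethylcyclohex-1-en-1-olato]aluminate | [Li+].C[Al-](C)(C)OC1=C(C)[C@H](C)CCC1 | intermediate (not isolated)
5 | (2S,3R)-2-(but-2-yn-1-yl)-2,3-dimethylcyclohexan-1-one | O=C1CCC[C@@H](C)[C@]1(C)CC#CC | intermediate
6 | lithium (5R,6S)-6-(but-2-yn-1-yl)-5,6-dimethylcyclohex-1-en-1-olate | [Li]OC1=CCC[C@@H](C)[C@]1(C)CC#CC | intermediate (not isolated)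
7 | (5R,6S)-6-(but-2-yn-1-yl)-5,6-dimethylcyclohex-1-en-1-yl trifluoromethanesulfonate | O=S(=O)(OC1=CCC[C@@H](C)[C@]1(C)CC#CC)C(F)(F)F | intermediate
8 | (5R,6S)-6-(but-2-yn-1-yl)-1,5,6-trimethylcyclohex-1-ene | CC1=CCC[C@@H](C)[C@]1(C)CC#CC | intermediate
9 | potassium 4-[(1S,6R)-1,2,6-trimethylcyclohex-2-en-1-yl]but-1-yn-1-ide | CC1=CCC[C@@H](C)[C@]1(C)CCC#[C-].[K+] | intermediate (not isolated)
10 | (5R,6S)-6-(but-3-yn-1-yl)-1,5,6-trimethylcyclohex-1-ene | CC1=CCC[C@@H](C)[C@]1(C)CCC#C | intermediate
11 | oxirane | C1CO1 | starting material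
12 | dimethyl{(1E)-2-methyl-4-[(1S,6R)-1,2,6-trimethylcyclohex-2-en-1-yl]but-1-en-1-yl}alumane | CC1=CCC[C@@H](C)[C@]1(C)CC/C(C)=C/[Al](C)C | intermediate (not isolated)
13 | lithium butyl(dimethyl){(1E)-2-methyl-4-[(1S,6R)-1,2,6-trimethylcyclohex-2-en-1-yl]but-1-en-1-yl}aluminate | CC1=CCC[C@@H](C)[C@]1(C)CC/C(C)=C/[Al-](C)(C)CCCC.[Li+] | intermediate (not isolated)
14 | (3E)-4-methyl-6-[(1S,6R)-1,2,6-trimethylcyclohex-2-en-1-yl]hex-3-en-1-ol | CC1=CCC[C@@H](C)[C@]1(C)CC/C(C)=C/CCO | intermediate
15 | (5R,6S)-6-[(3E)-6-iodo-3-methylhex-3-en-1-yl]-1,5,6-trimethylcyclohex-1-ene | CC1=CCC[C@@H](C)[C@]1(C)CC/C(C)=C/CCI | intermediate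
16 | pent-4-enoyl chloride | C=CCCC(=O)Cl | starting material
17 | N-benzylaniline | C(Nc1ccccc1)c1ccccc1 | starting material
18 | N-benzyl-N-phenylpent-4-enamide | C=CCCC(=O)N(Cc1ccccc1)c1ccccc1 | intermediate
19 | 3-bromofuran | Brc1ccoc1 | starting material
20 | N-benzyl-5-(9-borabicyclo[3.3.1]nonan-9-yl)-N-phenylpentanamide | O=C(CCCCB1C2CCCC1CCC2)N(Cc1ccccc1)c1ccccc1 | intermediate (not isolated)
21 | N-benzyl-5-(furan-3-yl)-N-phenylpentanamide | O=C(CCCCc1ccoc1)N(Cc1ccccc1)c1ccccc1 | intermediate
22 | lithium 1-[benzyl(phenyl)amino]-5-(furan-3-yl)pent-1-en-1-olate | [Li]OC(=CCCCc1ccoc1)N(Cc1ccccc1)c1ccccc1 | intermediate (not isolated)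
23 | rac-N-benzyl-2-bromo-5-(furan-3-yl)-N-phenylpentanamide | O=C(C(Br)CCCc1ccoc1)N(Cc1ccccc1)c1ccccc1 | intermediate
24 | iodo{(3E)-4-methyl-6-[(1S,6R)-1,2,6-trimethylcyclohex-2-en-1-yl]hex-3-en-1-yl}zinc | CC1=CCC[C@@H](C)[C@]1(C)CC/C(C)=C/CC[Zn]I | intermediate (not isolated)
25 | (2S,5E)-N-benzyl-2-[3-(furan-3-yl)propyl]-6-methyl-N-phenyl-8-[(1S,6R)-1,2,6-trimethylcyclohex-2-en-1-yl]oct-5-enamide | CC1=CCC[C@@H](C)[C@]1(C)CC/C(C)=C/CC[C@H](CCCc1ccoc1)C(=O)N(Cc1ccccc1)c1ccccc1 | intermediate
26 | (2S,5E)-2-[3-(furan-3-yl)propyl]-6-methyl-8-[(1S,6R)-1,2,6-trimethylcyclohex-2-en-1-yl]oct-5-en-1-ol | CC1=CCC[C@@H](C)[C@]1(C)CC/C(C)=C/CC[C@H](CCCc1ccoc1)CO | intermediate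
27 | pyridinium (2S,5E)-2-[3-(furan-3-yl)propyl]-6-methyl-8-[(1S,6R)-1,2,6-trimethylcyclohex-2-en-1-yl]oct-5-en-1-yl sulfate | CC1=CCC[C@@H](C)[C@]1(C)CC/C(C)=C/CC[C@H](CCCc1ccoc1)COS(=O)(=O)[O-].c1cc[nH+]cc1 | intermediate (not isolated)
28 | (2S,5E)-2-[3-(furan-3-yl)propyl]-6-methyl-8-[(1S,6R)-1,2,6-trimethylcyclohex-2-en-1-yl]oct-5-en-1-yl hydrogen sulfate | CC1=CCC[C@@H](C)[C@]1(C)CC/C(C)=C/CC[C@H](CCCc1ccoc1)COS(=O)(=O)O | target

**Step count and risks**

Total steps: 12. Longest linear sequence: 9 (steps 1 to 6, then 10, 11 and 12); steps 7 to 9 make the second fragment.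

Steps most likely to fail:

Step 1. The aluminium enolate may alkylate sluggishly or with poor diastereoselectivity in one pot. The fallback sets out from 1 and comes back at 5. The conjugate addition is run alone, aluminium enolate 3 is silylated with Me3SiOTf, and the silyl enol ether trimethyl{[(3R)-2,3-dimethylcyclohex-1-en-1-yl]oxy}silane F1 is isolated (its ee can be measured here). F1 is cleaved with MeLi in THF to the aluminium-free lithium (3R)-2,3-dimethylcyclohex-1-en-1-olate F2, which is alkylated with 2 in THF/DMPU to give 5.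

Step 9. The positive-bromine reagent may attack the furan, or the product may be brominated twice. The fallback sets out from 21 and comes back at 23. Enolate 22 is oxidised with 2-(phenylsulfonyl)-3-phenyloxaziridine to the racemic α-hydroxy amide N-benzyl-5-(furan-3-yl)-2-hydroxy-N-phenylpentanamide F3. The hydroxyl is then exchanged for bromide with CBr4/PPh3, so that bromine arrives as bromide ion by SN2 and no electrophilic bromine source ever meets the furan.

Step 10. The furan may bind nickel or trap the α-amido radical, and the remote centre rests on catalyst control alone. The fallback sets out from 18 (with 24 made from 15 as before) and comes back at 25; the heterocycle is brought in only after the coupling. The lithium enolate of 18, lithium 1-[benzyl(phenyl)amino]penta-1,4-dien-1-olate F4, is brominated with BrCCl2CCl2Br to racemic N-benzyl-2-bromo-N-phenylpent-4-enamide F5. F5 is coupled with 24 under the same NiCl2·DME/(R)-(i-Pr)-Pybox conditions to give the allyl amide (2R,5E)-N-benzyl-6-methyl-N-phenyl-2-(prop-2-en-1-yl)-8-[(1S,6R)-1,2,6-trimethylcyclohex-2-en-1-yl]oct-5-enamide F6. This has the same spatial arrangement as 25; the descriptor changes only because allyl outranks the long chain. The single terminal alkene of F6 is hydroborated with 9-BBN to the borane (2S,5E)-N-benzyl-2-[3-(9-borabicyclo[3.3.1]nonan-9-yl)propyl]-6-methyl-N-phenyl-8-[(1S,6R)-1,2,6-trimethylcyclohex-2-en-1-yl]oct-5-enamide F7, and Suzuki coupling with 19 (PdCl2(dppf), K3PO4) gives 25.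

**Further compounds**

F1 | step 1 | trimethyl{[(3R)-2,3-dimethylcyclohex-1-en-1-yl]oxy}silane | C[Si](C)(C)OC1=C(C)[C@H](C)CCC1
F2 | step 1 | lithium (3R)-2,3-dimethylcyclohex-1-en-1-olate | [Li]OC1=C(C)[C@H](C)CCC1
F3 | step 9 | rac-N-benzyl-5-(furan-3-yl)-2-hydroxy-N-phenylpentanamide | O=C(C(O)CCCc1ccoc1)N(Cc1ccccc1)c1ccccc1
F4 | step 10 | lithium 1-[benzyl(phenyl)amino]penta-1,4-dien-1-olate | [Li]OC(=CCC=C)N(Cc1ccccc1)c1ccccc1
F5 | step 10 | rac-N-benzyl-2-bromo-N-phenylpent-4-enamide | C=CCC(Br)C(=O)N(Cc1ccccc1)c1ccccc1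
F6 | step 10 | (2R,5E)-N-benzyl-6-methyl-N-phenyl-2-(prop-2-en-1-yl)-8-[(1S,6R)-1,2,6-trimethylcyclohex-2-en-1-yl]oct-5-enamide | CC1=CCC[C@@H](C)[C@]1(C)CC/C(C)=C/CC[C@H](CC=C)C(=O)N(Cc1ccccc1)c1ccccc1
F7 | step 10 | (2S,5E)-N-benzyl-2-[3-(9-borabicyclo[3.3.1]nonan-9-yl)propyl]-6-methyl-N-phenyl-8-[(1S,6R)-1,2,6-trimethylcyclohex-2-en-1-yl]oct-5-enamide | CC1=CCC[C@@H](C)[C@]1(C)CC/C(C)=C/CC[C@H](CCCB1C2CCCC1CCC2)C(=O)N(Cc1ccccc1)c1ccccc1
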